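Late in a run like this, what to watch is whether initiating radicals still meet each molecule that dissolves.

solid substrate 1.5 M; reagent 1.30 equiv; initiator 5 mol%; time 3.0 h

    starting material + initiating radical → capped initiator + first chain carrier (k1 = 12000 M⁻¹ s⁻¹)
    solid substrate ⇌ starting material, rate k2*(cs2 - [starting material]) while solid is left; crystals form when [starting material] > cs2 (cs2 = 0.053 M, k2 = 0.0072 min⁻¹)
    initiator → 2 initiating radical (k3 = 0.014 min⁻¹)
    first chain carrier → ended carrier (k4 = 2200 min⁻¹)
    starting material + second chain carrier → by-product + first chain carrier (k5 = 29000 M⁻¹ min⁻¹)
    reagent + first chain carrier → product + second chain carrier (k6 = 23000 M⁻¹ min⁻¹)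
    2 second chain carrier → ended chains (k7 = 5.5 × 10⁷ M⁻¹ s⁻¹)

- the product standing at 3.0 h, as a percentage of the solid substrate charged
- concentration of starting material in solution at 3.0 h, in percent of saturation

We begin with a rule of thumb: a solid over a nearly empty solution dissolves at its top rate, the dissolution coefficient times the solubility, 3.82 × 10⁻⁴ M min⁻¹, which we call the feed. In this flask the initiator first makes initiating radicals at 0.00210 M min⁻¹, faster than the feed, so we take dissolution as the rate-limiting step for as long as radicals stand, and assume one product per dissolved molecule.

The correction is the first chain carrier lost to ended carrier. Reagent takes it 20.4 times as fast as that loss, so a share 0.953 goes on to product: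

y ≈ feed × time × share / solid charged = 4.37%

By 3.0 h we reckon that radicals made less radicals taken leave 0.0692 M, and we let their capture of starting material balance the feed:

sat ≈ <0.001%

The rule has a border. In our rule each dissolved molecule takes one radical, and the initiator charged can give 0.150 M. We reckon that the feed uses these up in

6.55 h

This is later than 3.0 h, so this flask stands inside the border.

The forecast gives y = 4.36%, within 4.2% to 4.5%, and sat <0.001%, on the grounds that “Radicals therefore outrun dissolution, and their only sink is starting material”.

The simulation gives y = 4.36% and sat = 0%.

In this flask at 3.00 h, initiating radical is made at 0.444 of the rate at which it is used, and it reads 0.0731 M at 1.50 h and 0.0692 M at 3.00 h. That falling reading is the one to follow.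

Read at 12 h, past the border, the same flask has a feed ceiling of 18.3%, above the radical charge of 10.0%, so we reckon 9.53% from the radical charge times the share. The computed result there is 9.66%, with initiator at 0% of its charge and starting material at 3.15% of the solid substrate charged.

The rate constants were chosen freely.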